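The route rests on cutting C13–C14 of the henicosanenitrile chain. The key step exploits the fact that these atoms are unbranched, unactivated methylenes in the (CH2)20 tether between the nitrile carbon C1 and C5 of the 2-formylpyrrole ring, so each cut end is an unhindered primary carbon. Both ends are naturally ω-halide (electrophilic) termini. C13 is therefore reversed in polarity by 9-BBN hydroboration of tridec-12-enenitrile. Room-temperature Pd/PCy3 alkyl–alkyl Suzuki coupling of this borane with 5-(8-bromooctyl)-1H-pyrrole-2-carbaldehyde joins the halves and delivers the target directly, with nitrile, N–H and aldehyde unprotected. The bromide comes from one Pd/norbornene C5–H alkylation of pyrrole-2-carbaldehyde.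

Key step: step 3

Remark: the target has no stereocentre and no C=C bond, so no stereocontrol is needed. 9-BBN is drawn as its monomer.

Step 1
Reactants: 1 acetonitrile; 2 11-bromoundec-1-ene
Product: 4 tridec-12-enenitrile, via lithioacetonitrile 3 (not isolated)
Conditions: MeCN (1.6 equiv), n-BuLi (1.5 equiv), THF, −78 °C; then 2, −78 °C → rt
Reagents that add atoms: none
Why: SN2 alkylation of an α-cyano carbanion (lithioacetonitrile) by an unhindered primary bromide adds the two-carbon nitrile terminus in one operation, the excess of anion at low temperature should limit over-alkylation, and the isolated terminal alkene is inert.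

Step 2
Reactants: 5 1H-pyrrole-2-carbaldehyde; 6 1,8-dibromooctane (4 equiv)
Product: 7 5-(8-bromooctyl)-1H-pyrrole-2-carbaldehyde
Conditions: PdCl2(MeCN)2 (10 mol%), norbornene (2 equiv), KHCO3 (3 equiv), DMA, 90 °C, air
Reagents that add atoms: none
Why: This is a Catellani-type Pd(II)/norbornene-cocatalysed C–H alkylation, known for acceptor-substituted N–H pyrroles with primary alkyl bromides, in which N-palladation and aminopalladation of norbornene steer C–H palladation to C5 (the only C–H next to nitrogen), the palladacycle takes up one C–Br bond, reductive elimination and norbornene extrusion give 7, the weak base holds N-alkylation down, and the excess of 6 should keep the second bromide untouched.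

Step 3
Reactants: 4 tridec-12-enenitrile (1.3 equiv); 8 9-borabicyclo[3.3.1]nonane (9-BBN, 1.25 equiv); 7 5-(8-bromooctyl)-1H-pyrrole-2-carbaldehyde
Product: 10 21-(5-formyl-1H-pyrrol-2-yl)henicosanenitrile (target), via B-(12-cyanododecyl)-9-BBN 9 (not isolated)
Conditions: 4, 9-BBN (0.5 M in THF), 0 °C → rt; then 7, Pd(OAc)2 (4 mol%), PCy3 (8 mol%), K3PO4·H2O (2 equiv), THF, rt
Reagents that add atoms: none
Why: 9-BBN adds to the monosubstituted alkene of 4 in the anti-Markovnikov sense much faster than it attacks the nitrile, so boron sits on C13 and this terminus becomes the nucleophile, while the slight excess of 4 consumes every B–H bond before the aldehyde 7 enters. The electron-rich Pd(0)/PCy3 complex inserts into the unhindered primary C14–Br bond of 7 by an SN2-type oxidative addition, the borate formed from 9 and K3PO4·H2O transfers its primary alkyl group (not the secondary bicyclic B–C bonds) to palladium, and reductive elimination forms C13–C14 ahead of β-hydride elimination because the phosphine is bulky and strongly donating. The closest known reaction type is this one itself, the room-temperature alkyl–alkyl Suzuki–Miyaura coupling of B-alkyl-9-BBN reagents with unactivated primary alkyl bromides bearing β-hydrogens, which tolerates nitriles. No ring is closed and no stereocentre is created. The step needs cross-coupling over homocoupling, secured by the fixed nucleophile and electrophile roles of 9 and 7. It also needs reaction at C–Br rather than at N–H or CHO, secured by the mild, sparingly soluble base at room temperature and by the vinylogous-amide character of the 2-formylpyrrole carbonyl, which resists trialkylboranes.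

Compound list
1 | acetonitrile | CC#N | starting material
2 | 11-bromoundec-1-ene | C=CCCCCCCCCCBr | starting material
3 | lithioacetonitrile | [Li]CC#N | intermediate
4 | tridec-12-enenitrile | N#CCCCCCCCCCCC=C | intermediate
5 | 1H-pyrrole-2-carbaldehyde | O=Cc1ccc[nH]1 | starting material
6 | 1,8-dibromooctane | BrCCCCCCCCBr | starting material
7 | 5-(8-bromooctyl)-1H-pyrrole-2-carbaldehyde | O=Cc1ccc(CCCCCCCCBr)[nH]1 | intermediate
8 | 9-borabicyclo[3.3.1]nonane (9-BBN, commercial THF solution, drawn as monomer) | B1C2CCCC1CCC2 | starting material
9 | 13-(9-borabicyclo[3.3.1]nonan-9-yl)tridecanenitrile (B-(12-cyanododecyl)-9-BBN) | N#CCCCCCCCCCCCCB1C2CCCC1CCC2 | intermediate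
10 | 21-(5-formyl-1H-pyrrol-2-yl)henicosanenitrile | N#CCCCCCCCCCCCCCCCCCCCCc1ccc(C=O)[nH]1 | target

Total step count: 3. Longest linear sequence: 2 (step 1 → step 3, or step 2 → step 3).

Steps most likely to fail

Step 2. The C–H alkylation may suffer in three ways: competing N-alkylation of the acidified N–H, a second coupling at the remote C–Br terminus, or deactivation of palladium through N,O-chelation by the formylpyrrolide. The fallback replaces C–H palladation by directed lithiation. It sets out from 5 (with 6) and returns at 7.
- Condensation of 5 with aqueous dimethylamine should give the 6-(dimethylamino)-1-azafulvene dimer F1, in which the aldehyde and the N–H are masked together.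
- t-BuLi in THF at about −15 °C should lithiate the pyrrole carbon next to each nitrogen, giving the dilithio dimer F2.
- An excess of 6 should alkylate it to the bis(8-bromooctyl) dimer F3.
- Brief hydrolysis with aqueous NaOAc at reflux should release two molecules of 7.

Step 3. The coupling may be eroded by β-hydride elimination of the alkylpalladium intermediate, by slow transmetalation if the deprotonated formylpyrrole binds palladium or boron, or by base-induced N-alkylation. The fallback is a Ni–H reductive hydroalkylation of the alkene. It sets out from 4 and 7 and returns at 10 without any new compound.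
- Conditions: NiBr2·diglyme, 4,4'-di-tert-butyl-2,2'-bipyridine, (EtO)2MeSiH, Na2CO3, NaI, DMA, rt.
- A nickel hydride should add anti-Markovnikov to the terminal alkene of 4 and place nickel on C13.
- The bromide 7 enters as a primary radical, and reductive elimination forms the same C13–C14 bond without a boron reagent or phosphine.

Step 1. Proton transfer between the product nitrile and lithioacetonitrile may lead to over-alkylation, and the hard carbanion may cause some elimination of HBr. The fallback uses a soft stabilised carbanion followed by dealkoxycarbonylation. It sets out from 2 and returns at 4.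
- Alkylation of excess ethyl cyanoacetate with 2 (K2CO3, DMF, 60 °C) should give racemic ethyl 2-cyanotridec-12-enoate F4.
- A Krapcho reaction (LiCl, wet DMSO, 150 °C) should convert F4 into 4.

Further compounds
F1 | step 2 | 6-(dimethylamino)-1-azafulvene dimer (5,10-bis(dimethylamino)-5H,10H-dipyrrolo[1,2-a:1',2'-d]pyrazine) | CN(C)C1c2cccn2C(N(C)C)c2cccn12
F2 | step 2 | dilithio dimer (lithium on the pyrrole carbon next to each nitrogen of F1) | CN(C)C1c2ccc([Li])n2C(N(C)C)c2ccc([Li])n12
F3 | step 2 | bis(8-bromooctyl) dimer | CN(C)C1c2ccc(CCCCCCCCBr)n2C(N(C)C)c2ccc(CCCCCCCCBr)n12
F0 | step 3 | none | none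
F4 | step 1 | ethyl 2-cyanotridec-12-enoate (racemic) | CCOC(=O)C(C#N)CCCCCCCCCC=C
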